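The readings come from a simulation with constants of no real substance, and the scatter is random.

Late in the birch run, starting material read 1.6% by 1.50 min, and target fell from 60.3% there to 3.4% at 6.00 min. I took the catalyst as free by then and the fall as pseudo-first-order in target, its rate proportional to catalyst. So I counted each flask's progress as dose, catalyst charged × time. Two runs supported this clock: cedar at dose 3.70 mM·min held 45.1% of the charge as target, and birch at dose 3.15 mM·min held 44.4%.

| flask | starting material | capture agent | free catalyst | remark | time |
|---|---|---|---|---|---|
| cedar | 20 mM | 1 mM | 0.37 mM | run made earlier |  |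
| birch | 20 mM | 1 mM | 6.3 mM | run made earlier |  |
| red | 20 mM | 1.00 mM | 0.30 mM |  | 20 min |
| violet | 20 mM | 1.00 mM | 4.0 mM |  | 20 min |
| grey | 20 mM | 1.00 mM | 2.0 mM |  | 20 min |
| teal | 20 mM | 1.00 mM | 1.0 mM |  | 20 min |

- cedar (time / min: target / %, starting material / %): 0.500: 3.1, 95.5; 1.50: 9.3, 88.7; 3.00: 17.8, 78.6; 4.00: 22.2, 71.9; 6.00: 31.4, 60.3; 8.00: 38.3, 50.4; 10.0: 45.1, 39.6
- birch (time / min: target / %, starting material / %): 0.500: 44.4, 32.5; 1.50: 60.3, 1.6; 3.00: 26.5, 0; 4.00: 13.9, 0; 6.00: 3.4, 0; 8.00: 2.1, 0; 10.0: 0.6, 0.5

(scatter of a reading: 0.5 percentage points)

* the flasks by amount of target, in percent of the starting material charged, highest first, at 20 min (red / violet / grey / teal)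
* the same order at 2.0 min (red / violet / grey / teal)
* the amount of target, in percent of the starting material charged of the flask you put first, at 20 min
* the amount of target, in percent of the starting material charged of the flask you put last, at 20 min

- the earlier runs were read with a standard deviation of 0.5 percentage points

My first estimate was the dose that takes target's share of the charge down by a factor of 2, from the birch readings:

wear dose, first estimate = 6.83 mM·min

Carried from birch's 1.50 min reading to violet's dose of 80.0 mM·min, this gave 0.0470%.

The weak link was that starting point, where some starting material was still feeding target. Birch's target fell at 0.548 min⁻¹ up to 3.00 min, slower than the 0.684 min⁻¹ after it. So I restarted from 3.00 min, where starting material read 0%: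

wear dose, the dose that takes target down by a factor of 2 = 6.38 mM·min

teal at 20 min: 23.5%

grey at 20 min: 2.68%

violet at 20 min: 0.0347%

Red's dose of 6.00 mM·min lay between birch's first two readings, so I interpolated there:

red at 20 min: 51.6%

At 2.0 min, violet's dose of 8.00 mM·min lay between birch's 3.15 mM·min and 9.45 mM·min, and target read higher at the second of these, 60.3% against 44.4%. Those two readings do not show where target peaked between them, so ranking the flasks by catalyst at 2.0 min was only my estimate.

The forecast gave red > teal > grey > violet at 20 min, violet > grey > teal > red at 2.0 min, 56% and 0.2%, on the ground that “Both steps look catalyst-driven”, and its two numbers stood above my red and violet.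

The flasks gave red > teal > grey > violet at 20 min and violet > grey > teal > red at 2.0 min, with 52.0% in red and 0.0359% in violet.

    starting material + free catalyst → catalyst intermediate (k = 19.0 M⁻¹ s⁻¹)
    catalyst intermediate ⇌ free catalyst + target (K = 0.0550 M, k = 0.0760 s⁻¹)
    free catalyst + target → free catalyst + over-reaction product (k = 2.10 M⁻¹ s⁻¹)
    catalyst intermediate + capture agent → trapped intermediate (k = 0.860 M⁻¹ s⁻¹)
    starting material + target → side product (k = 0.0290 M⁻¹ s⁻¹)

In violet, 92.3% of the catalyst charged stood free at 20.0 min. Grey held 24.7% target at 10.0 min, and the wear dose of 6.38 mM·min took that, over grey's further dose of 20.0 mM·min, to 2.81%; grey read 3.27% at 20.0 min.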